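**Retrosynthetic overview**

- Feature: C5–C20 is a hidden C2-symmetric sixteen-carbon unit. C6 and C19 are both S-configured, oxygen-bearing carbons, each carries one outer carbon (C5, C20), and twelve methylenes (C7–C18) join them.
- Disconnections: the lactone bond O(C19)–C1; C4–C5 (trans-oxiranyllithium plus a silylated propynal, C1 added afterwards as CO2Me); C20–C21 (dithiane anion plus epoxide); C7–C8 and C17–C18 together (bis-Grignard reagent of 1,10-dibromodecane plus two (S)-epichlorohydrin).
- Ring order: both oxiranes are closed from the bis-chlorohydrin in step 3 (one is later opened at C20, the other stays as the C5–C6 epoxide); the 20-membered lactone is closed in step 21.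
- Stereocentres: C6 and C19 from epichlorohydrin, C23 from (R)-propylene oxide, C21 by 1,3-syn reduction, C5 by trans-lithiation, C4 by catalyst-controlled reduction.

Key step: step 2

Remark: locants C1–C24 follow the target (C1 lactone carbonyl, C24 methyl). The spatial arrangement at every centre is that of the target throughout; the formal R/S label of C5 and C21 changes with the groups on neighbouring oxygens, so the SMILES strings are decisive.

**Route**

Step 1
Reactants: 1 1,10-dibromodecane
Product: 2 decane-1,10-diylbis(magnesium bromide) (titrated THF solution)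
Conditions: Mg turnings (excess), 1,2-dibromoethane (cat.), THF, 45 °C, slow addition
Reagents that add atoms: magnesium, [Mg]
Why: Grignard formation by insertion of Mg into both primary C–Br bonds; slow addition at moderate dilution should hold back Wurtz coupling, and a ten-carbon tether does not cyclise.

Step 2
Reactants: 2 decane-1,10-diylbis(magnesium bromide); 3 (S)-epichlorohydrin (2.6 equiv)
Product: 4 (2S,15S)-1,16-dichlorohexadecane-2,15-diol
Conditions: CuI (10 mol%), THF, −40 °C, slow addition of 2, then −20 °C; aq. NH4Cl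
Reagents that add atoms: none
Why: Each C–Mg terminus is transmetalated to an organocopper species (from catalytic CuI), which opens (S)-epichlorohydrin by SN2 attack at the unsubstituted oxirane carbon, forming C7–C8 and C17–C18 and giving the bis(magnesium alkoxide) of 4. The closest known reaction type is the copper-catalysed Grignard opening of epichlorohydrin to 1-chloroalkan-2-ols, run here at both ends of one bis-Grignard reagent. No ring is closed and no stereocentre is created: C6 and C19 are carried in from the two epichlorohydrin molecules because the C–O bond at each stereocentre is never touched. The step needs only regioselectivity (oxirane CH2 over CH2Cl and over the substituted carbon), which the soft copper nucleophile, the least hindered carbon and the low temperature should secure; the low temperature should also keep the magnesium chlorohydrinate from closing to an epoxide that could take up a second Grignard end. Excess epichlorohydrin should drive both ends to completion. Because 4 is C2-symmetric, any minor enantiomer of 3 should end up mainly in the meso diol, which crystallisation of 4 can remove.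

Step 3
Reactants: 4 (2S,15S)-1,16-dichlorohexadecane-2,15-diol
Product: 5 (2S,15S)-1,2:15,16-diepoxyhexadecane
Conditions: K2CO3, MeOH/THF, rt
Reagents that add atoms: none
Why: Twofold intramolecular Williamson closure (3-exo-tet); each alkoxide displaces chloride at the CH2 group, so the C–O stereocentres C6 and C19 are retained.

Step 4
Reactants: 6 1,3-dithiane; 7 (R)-propylene oxide
Product: 9 (R)-1-(1,3-dithian-2-yl)propan-2-ol, via 2-lithio-1,3-dithiane 8 (not isolated)
Conditions: n-BuLi, THF, −30 °C; then 7, −30 → 0 °C; H2O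
Reagents that add atoms: none
Why: Corey–Seebach alkylation; the lithiated dithiane opens the epoxide at its CH2 group by SN2, so the C23 stereocentre is imported unchanged.

Step 5
Reactants: 9 (R)-1-(1,3-dithian-2-yl)propan-2-ol
Product: 10 2-[(2R)-2-(4-methoxybenzyloxy)propyl]-1,3-dithiane
Conditions: NaH, 4-methoxybenzyl chloride, Bu4NI (cat.), THF/DMF, 0 °C → rt
Reagents that add atoms: 4-methoxybenzyl chloride, COc1ccc(CCl)cc1
Why: Williamson etherification of the secondary alkoxide; the dithiane C–H is not acidic enough for NaH.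

Step 6
Reactants: 10 2-[(2R)-2-(4-methoxybenzyloxy)propyl]-1,3-dithiane; 5 (2S,15S)-1,2:15,16-diepoxyhexadecane (3 equiv)
Product: 12 (2S)-1-{2-[(2R)-2-(4-methoxybenzyloxy)propyl]-1,3-dithian-2-yl}-14-[(2S)-oxiran-2-yl]tetradecan-2-ol, via lithiated dithiane 11 (not isolated)
Conditions: n-BuLi, THF, −30 °C; cannulated into 5, THF/DMPU, −30 → 0 °C; H2O; excess 5 recovered
Reagents that add atoms: none
Why: Corey–Seebach opening of one oxirane at its terminal carbon (C20) forms C20–C21; the two ends of 5 are homotopic, so mono-opening can give no regio- or stereoisomer, only a statistical mixture that the excess of recoverable 5 should bias toward 12.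

Step 7
Reactants: 12 the C19 alcohol from step 6
Product: 13 triethylsilyl ether of 12 at C19
Conditions: Et3SiCl, imidazole, DMAP (cat.), DMF, 0 °C → rt
Reagents that add atoms: chlorotriethylsilane, CC[Si](Cl)(CC)CC
Why: Silylation of the only free hydroxyl with a group that survives organolithium bases and can later be removed in the presence of tert-butyldimethylsilyl ethers.

Step 8
Reactants: 13 triethylsilyl ether of 12
Product: 14 (2R,6S)-2-(4-methoxybenzyloxy)-18-[(2S)-oxiran-2-yl]-6-(triethylsilyloxy)octadecan-4-one (C21 ketone)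
Conditions: MeI, CaCO3, MeCN/H2O (9:1), 40 °C
Reagents that add atoms: water, O
Why: Dithiane hydrolysis by S-methylation and attack of water under buffered, neutral conditions, which the epoxide and both ethers should tolerate.

Step 9
Reactants: 14 the C21 ketone
Product: 15 (2R,6S)-2-hydroxy-18-[(2S)-oxiran-2-yl]-6-(triethylsilyloxy)octadecan-4-one
Conditions: DDQ, CH2Cl2/pH 7 phosphate buffer, 0 °C
Reagents that add atoms: none
Why: Oxidative cleavage of the 4-methoxybenzyl ether (benzylic hydride abstraction, then hydrolysis) frees the C23 hydroxyl needed to direct the reduction.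

Step 10
Reactants: 15 the β-hydroxy ketone
Product: 17 (2R,4R,6S)-18-[(2S)-oxiran-2-yl]-6-(triethylsilyloxy)octadecane-2,4-diol, via diethylboron chelate 16 (not isolated)
Conditions: Et2BOMe, THF/MeOH (4:1), −78 °C; NaBH4, −78 °C; AcOH, then co-evaporation with MeOH
Reagents that add atoms: none
Why: Narasaka–Prasad reduction; boron ties the C23 oxygen and the C21 carbonyl into a six-membered chelate and external hydride attacks axially, which should give the 1,3-syn diol, i.e. C21 in the target configuration.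

Step 11
Reactants: 17 the syn-diol
Product: 18 (2R,4R,6S)-2,4-bis(tert-butyldimethylsilyloxy)-18-[(2S)-oxiran-2-yl]-6-(triethylsilyloxy)octadecane
Conditions: t-BuMe2SiCl, imidazole, DMAP (cat.), DMF, 40 °C
Reagents that add atoms: tert-butylchlorodimethylsilane, CC(C)(C)[Si](C)(C)Cl
Why: Bis-silylation with the chloride and imidazole rather than a silyl triflate, so that no Lewis acid meets the terminal epoxide.

Step 12
Reactants: 18 the silyl-protected terminal epoxide; 19 3-(trimethylsilyl)prop-2-ynal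
Product: 21 trans-5,6-epoxy-4-hydroxy alkyne (both C4 epimers; C2≡C3 capped with SiMe3), via trans-oxiranyllithium 20 (not isolated)
Conditions: s-BuLi, (−)-sparteine, Et2O/hexane, −90 °C; then 19, −90 → −78 °C; MeOH, then H2O
Reagents that add atoms: none
Why: Direct α-deprotonation of a terminal epoxide with s-BuLi and a diamine ligand removes the oxirane CH2 proton trans to the chain; the oxiranyllithium is configurationally stable at −90 °C and adds to the aldehyde with retention, so C4–C5 forms with the trans epoxide (C5 set by substrate control from C6), while C4 is not controlled here.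

Step 13
Reactants: 21 the epimeric epoxy alcohols
Product: 22 trans-5,6-epoxy-4-oxo alkyne (epoxy ynone)
Conditions: Dess–Martin periodinane, NaHCO3, CH2Cl2, 0 °C → rt
Reagents that add atoms: none
Why: Dess–Martin oxidation of the propargylic alcohol under buffered conditions merges both C4 epimers into one ketone.

Step 14
Reactants: 22 the epoxy ynone
Product: 23 (4R)-propargylic alcohol (C4 as in the target, threo to the epoxide)
Conditions: Ru[(S,S)-TsDPEN](p-cymene) (3 mol%; TsDPEN = N-tosyl-1,2-diphenylethylenediamine), i-PrOH, rt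
Reagents that add atoms: none
Why: Noyori asymmetric transfer hydrogenation of an α,β-acetylenic ketone under base-free conditions; the alkyne takes the place of the aryl group of the acetophenone model, so the (S,S) catalyst should deliver hydride to the face that gives the 4R alcohol under catalyst control.

Step 15
Reactants: 23 the (4R)-alcohol
Product: 24 C4 tert-butyldimethylsilyl ether of 23
Conditions: t-BuMe2SiCl, imidazole, DMF, rt
Reagents that add atoms: tert-butylchlorodimethylsilane, CC(C)(C)[Si](C)(C)Cl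
Why: Silylation of the C4 hydroxyl, which must stay masked so that the later Z-enoate cannot close to a butenolide.

Step 16
Reactants: 24 the silylated alkynylsilane
Product: 25 terminal alkyne (C2≡C3–H)
Conditions: K2CO3 (cat.), MeOH, 0 °C
Reagents that add atoms: none
Why: Methanolysis of the alkynyl C–SiMe3 bond, which is far more labile to methoxide than the silyl ethers.

Step 17
Reactants: 25 the terminal alkyne
Product: 27 methyl ynoate (C1 installed), via lithium acetylide 26 (not isolated)
Conditions: n-BuLi, THF, −78 °C; ClCO2Me, −78 → −40 °C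
Reagents that add atoms: methyl chloroformate, COC(=O)Cl
Why: Deprotonation of the terminal alkyne and C-acylation of the acetylide with the chloroformate forms C1–C2.

Step 18
Reactants: 27 the methyl ynoate
Product: 28 methyl (2Z)-enoate
Conditions: H2 (1 atm), Pd/CaCO3 poisoned with Pb(OAc)2 (Lindlar catalyst), quinoline, EtOAc/hexane, rt
Reagents that add atoms: none
Why: Lindlar semihydrogenation adds H2 syn across C2≡C3 and should stop at the Z-alkene; the epoxide and silyl ethers are inert.

Step 19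
Reactants: 28 the Z-enoate
Product: 29 C19 alcohol (hydroxy ester)
Conditions: HF·pyridine, excess pyridine, THF, 0 °C
Reagents that add atoms: none
Why: Buffered HF·pyridine should cleave the triethylsilyl ether much faster than the three secondary tert-butyldimethylsilyl ethers, freeing only the C19 hydroxyl.

Step 20
Reactants: 29 the hydroxy ester
Product: 30 seco acid
Conditions: LiOH, THF/MeOH/H2O, 0 °C → rt; then 0.5 M H3PO4 to pH 5, 0 °C; used at once
Reagents that add atoms: lithium hydroxide, [Li+].[OH-]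
Why: Saponification of the methyl ester (acyl–oxygen cleavage); the γ-oxygen is silylated, so the Z-enoate cannot lactonise to a butenolide.

Step 21
Reactants: 30 the seco acid
Product: 32 tris(tert-butyldimethylsilyl)-protected 20-membered lactone, via mixed anhydride 31 (not isolated)
Conditions: 2-methyl-6-nitrobenzoic anhydride (MNBA), DMAP, CH2Cl2 (about 1 mM), rt, slow addition of 30
Reagents that add atoms: none
Why: Shiina macrolactonisation; the mixed anhydride passes the acyl group to DMAP and the only free hydroxyl (C19) closes the 20-membered ring at room temperature and high dilution, with retention at C19 because the acyl–oxygen bond is the one formed.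

Step 22
Reactants: 32 the protected macrolactone
Product: 33 the target, CNP0461152.1
Conditions: Et3N·3HF, MeCN/THF, rt (plastic vessel)
Reagents that add atoms: none
Why: Global desilylation with a mildly acidic, non-basic fluoride source, so that no free alkoxide forms at C4 (which would translactonise to a butenolide) and the epoxide is not opened.

**Compound list**

1 | 1,10-dibromodecane | BrCCCCCCCCCCBr | starting material
2 | decane-1,10-diylbis(magnesium bromide) | Br[Mg]CCCCCCCCCC[Mg]Br | intermediate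
3 | (S)-epichlorohydrin | ClC[C@@H]1CO1 | starting material
4 | (2S,15S)-1,16-dichlorohexadecane-2,15-diol | ClC[C@@H](O)CCCCCCCCCCCC[C@H](O)CCl | intermediate
5 | (2S,15S)-1,2:15,16-diepoxyhexadecane | C1O[C@H]1CCCCCCCCCCCC[C@H]1CO1 | intermediate
6 | 1,3-dithiane | C1CSCSC1 | starting material
7 | (R)-propylene oxide | C[C@@H]1CO1 | starting material
8 | 2-lithio-1,3-dithiane | [Li]C1SCCCS1 | intermediate
9 | (R)-1-(1,3-dithian-2-yl)propan-2-ol | C[C@@H](O)CC1SCCCS1 | intermediate
10 | 2-[(2R)-2-(4-methoxybenzyloxy)propyl]-1,3-dithiane | C[C@@H](OCc1ccc(OC)cc1)CC1SCCCS1 | intermediate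
11 | 2-lithio derivative of 10 | C[C@@H](OCc1ccc(OC)cc1)CC2([Li])SCCCS2 | intermediate
12 | (2S)-1-{2-[(2R)-2-(4-methoxybenzyloxy)propyl]-1,3-dithian-2-yl}-14-[(2S)-oxiran-2-yl]tetradecan-2-ol | C[C@@H](OCc1ccc(OC)cc1)CC2(SCCCS2)C[C@@H](O)CCCCCCCCCCCC[C@H]3CO3 | intermediate
13 | C19 triethylsilyl ether of 12 | C[C@@H](OCc1ccc(OC)cc1)CC2(SCCCS2)C[C@@H](O[Si](CC)(CC)CC)CCCCCCCCCCCC[C@H]3CO3 | intermediate
14 | (2R,6S)-2-(4-methoxybenzyloxy)-18-[(2S)-oxiran-2-yl]-6-(triethylsilyloxy)octadecan-4-one | C[C@@H](OCc1ccc(OC)cc1)CC(=O)C[C@@H](O[Si](CC)(CC)CC)CCCCCCCCCCCC[C@H]1CO1 | intermediate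
15 | (2R,6S)-2-hydroxy-18-[(2S)-oxiran-2-yl]-6-(triethylsilyloxy)octadecan-4-one | C[C@@H](O)CC(=O)C[C@@H](O[Si](CC)(CC)CC)CCCCCCCCCCCC[C@H]1CO1 | intermediate
16 | diethylborinate (boron chelate) of 15 at the C23 oxygen | C[C@@H](OB(CC)CC)CC(=O)C[C@@H](O[Si](CC)(CC)CC)CCCCCCCCCCCC[C@H]1CO1 | intermediate
17 | (2R,4R,6S)-18-[(2S)-oxiran-2-yl]-6-(triethylsilyloxy)octadecane-2,4-diol | C[C@@H](O)C[C@@H](O)C[C@@H](O[Si](CC)(CC)CC)CCCCCCCCCCCC[C@H]1CO1 | intermediate
18 | (2R,4R,6S)-2,4-bis(tert-butyldimethylsilyloxy)-18-[(2S)-oxiran-2-yl]-6-(triethylsilyloxy)octadecane | C[C@@H](O[Si](C)(C)C(C)(C)C)C[C@@H](O[Si](C)(C)C(C)(C)C)C[C@@H](O[Si](CC)(CC)CC)CCCCCCCCCCCC[C@H]1CO1 | intermediate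
19 | 3-(trimethylsilyl)prop-2-ynal | C[Si](C)(C)C#CC=O | starting material
20 | trans-oxiranyllithium from 18 (Li on C5, trans to the chain) | C[C@@H](O[Si](C)(C)C(C)(C)C)C[C@@H](O[Si](C)(C)C(C)(C)C)C[C@@H](O[Si](CC)(CC)CC)CCCCCCCCCCCC[C@@H]1O[C@H]1[Li] | intermediate
21 | trans-5,6-epoxy-4-hydroxy-2-alkyne with SiMe3 on C2, both C4 epimers | C[C@@H](O[Si](C)(C)C(C)(C)C)C[C@@H](O[Si](C)(C)C(C)(C)C)C[C@@H](O[Si](CC)(CC)CC)CCCCCCCCCCCC[C@@H]1O[C@H]1C(O)C#C[Si](C)(C)C | intermediate
22 | trans-5,6-epoxy-4-oxo-2-alkyne with SiMe3 on C2 (epoxy ynone) | C[C@@H](O[Si](C)(C)C(C)(C)C)C[C@@H](O[Si](C)(C)C(C)(C)C)C[C@@H](O[Si](CC)(CC)CC)CCCCCCCCCCCC[C@@H]1O[C@H]1C(=O)C#C[Si](C)(C)C | intermediate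
23 | (4R)-propargylic alcohol from 22 | C[C@@H](O[Si](C)(C)C(C)(C)C)C[C@@H](O[Si](C)(C)C(C)(C)C)C[C@@H](O[Si](CC)(CC)CC)CCCCCCCCCCCC[C@@H]1O[C@H]1[C@H](O)C#C[Si](C)(C)C | intermediate
24 | C4 tert-butyldimethylsilyl ether of 23 | C[C@@H](O[Si](C)(C)C(C)(C)C)C[C@@H](O[Si](C)(C)C(C)(C)C)C[C@@H](O[Si](CC)(CC)CC)CCCCCCCCCCCC[C@@H]1O[C@H]1[C@H](O[Si](C)(C)C(C)(C)C)C#C[Si](C)(C)C | intermediate
25 | terminal alkyne from 24 | C[C@@H](O[Si](C)(C)C(C)(C)C)C[C@@H](O[Si](C)(C)C(C)(C)C)C[C@@H](O[Si](CC)(CC)CC)CCCCCCCCCCCC[C@@H]1O[C@H]1[C@H](O[Si](C)(C)C(C)(C)C)C#C | intermediate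
26 | lithium acetylide of 25 | C[C@@H](O[Si](C)(C)C(C)(C)C)C[C@@H](O[Si](C)(C)C(C)(C)C)C[C@@H](O[Si](CC)(CC)CC)CCCCCCCCCCCC[C@@H]1O[C@H]1[C@H](O[Si](C)(C)C(C)(C)C)C#C[Li] | intermediate
27 | methyl ynoate (C1–C24 chain complete) | C[C@@H](O[Si](C)(C)C(C)(C)C)C[C@@H](O[Si](C)(C)C(C)(C)C)C[C@@H](O[Si](CC)(CC)CC)CCCCCCCCCCCC[C@@H]1O[C@H]1[C@H](O[Si](C)(C)C(C)(C)C)C#CC(=O)OC | intermediate
28 | methyl (2Z)-enoate | C[C@@H](O[Si](C)(C)C(C)(C)C)C[C@@H](O[Si](C)(C)C(C)(C)C)C[C@@H](O[Si](CC)(CC)CC)CCCCCCCCCCCC[C@@H]1O[C@H]1[C@H](O[Si](C)(C)C(C)(C)C)/C=C\C(=O)OC | intermediate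
29 | C19 alcohol of 28 (hydroxy ester) | C[C@@H](O[Si](C)(C)C(C)(C)C)C[C@@H](O[Si](C)(C)C(C)(C)C)C[C@@H](O)CCCCCCCCCCCC[C@@H]1O[C@H]1[C@H](O[Si](C)(C)C(C)(C)C)/C=C\C(=O)OC | intermediate
30 | seco acid | C[C@@H](O[Si](C)(C)C(C)(C)C)C[C@@H](O[Si](C)(C)C(C)(C)C)C[C@@H](O)CCCCCCCCCCCC[C@@H]1O[C@H]1[C@H](O[Si](C)(C)C(C)(C)C)/C=C\C(=O)O | intermediate
31 | mixed anhydride of 30 with 2-methyl-6-nitrobenzoic acid | C[C@@H](O[Si](C)(C)C(C)(C)C)C[C@@H](O[Si](C)(C)C(C)(C)C)C[C@@H](O)CCCCCCCCCCCC[C@@H]1O[C@H]1[C@H](O[Si](C)(C)C(C)(C)C)/C=C\C(=O)OC(=O)c2c(C)cccc2[N+](=O)[O-] | intermediate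
32 | 4,21,23-tris(tert-butyldimethylsilyl) ether of the target macrolactone | C[C@@H](O[Si](C)(C)C(C)(C)C)C[C@@H](O[Si](C)(C)C(C)(C)C)C[C@@H]1CCCCCCCCCCCC[C@@H]2O[C@H]2[C@H](O[Si](C)(C)C(C)(C)C)/C=C\C(=O)O1 | intermediate
33 | CNP0461152.1: 20-membered (2Z)-4-hydroxy-5,6-epoxy macrolactone with a (2R,4R)-2,4-dihydroxypentyl side chain on C19 | C[C@@H](O)C[C@@H](O)C[C@@H]1CCCCCCCCCCCC[C@@H]2O[C@H]2[C@H](O)/C=C\C(=O)O1 | target

**Step count and risks**

Total step count: 22. Longest linear sequence: 20 steps (steps 1–3 and 6–22); steps 4–5 form a two-step branch that joins at step 6.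

Steps most likely to fail:

1. Step 12 (epoxide lithiation and aldehyde addition). The oxiranyllithium may decompose by α-elimination (carbenoid) pathways or be alkylated by excess s-BuLi before it meets the aldehyde, and lithiation of the hindered, polyoxygenated substrate may stay incomplete. The fallback sets out from 18 and comes back at 21, replacing the C–H lithiation by a one-carbon homologation and an epoxide transposition.
   - Dimethylsulfonium methylide (trimethylsulfonium iodide, n-BuLi, THF, −10 °C → rt) should open the terminal epoxide at C5 and eliminate dimethyl sulfide to give the (6S)-allylic alcohol F1, in which the new vinyl CH2 is C4.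
   - Matched Sharpless asymmetric epoxidation (Ti(OiPr)4, L-(+)-diisopropyl tartrate, t-BuOOH, 4 Å sieves, CH2Cl2, −20 °C) should give the erythro 4,5-epoxy-6-ol F2.
   - Payne rearrangement (aq. NaOH, t-BuOH, rt) should move the oxirane to C5–C6 with inversion at C5 and retention at C6, giving the trans-5,6-epoxy-4-ol F3.
   - Dess–Martin oxidation (NaHCO3, CH2Cl2) gives the trans-epoxy aldehyde F4.
   - Commercial LiC≡CSiMe3 (THF, −78 °C) adds to the aldehyde and returns to 21 as the C4 epimer mixture, which steps 13 and 14 correct as before.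

2. Step 21 (macrolactonisation of the Z-enoic seco acid). Oligomerisation may compete, the Z-alkene may isomerise to E through reversible conjugate addition of DMAP to the activated acyl species, and the carboxylate, held close to C5 by the Z-alkene, may open the epoxide. The fallback sets out from 27 and comes back at 32, closing the ring before the alkene exists.
   - Selective cleavage of the triethylsilyl ether (HF·pyridine, pyridine, THF, 0 °C) gives the C19-hydroxy methyl ynoate F5.
   - Saponification (LiOH, THF/H2O, 0 °C) gives the hydroxy ynoic acid F6.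
   - Shiina lactonisation (MNBA, DMAP, CH2Cl2, high dilution, rt) through the mixed anhydride F7 should give the macrocyclic ynoate F8; its linear C2≡C3 unit keeps the carboxyl away from the epoxide and has no geometry to lose.
   - Lindlar semihydrogenation inside the ring (H2, Pd/CaCO3 poisoned with Pb(OAc)2, quinoline) then gives 32.

3. Step 14 (catalyst-controlled reduction at C4). Facial selectivity may be poor if the bias of the adjacent epoxide opposes the catalyst, and the epoxy ketone may be opened under transfer-hydrogenation conditions. The fallback sets out from 22 and comes back at 25, using substrate control followed by inversion.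
   - Chelation-controlled reduction with Zn(BH4)2 (Et2O, −30 °C) should give the erythro (4S)-alcohol F9.
   - Mitsunobu inversion (4-nitrobenzoic acid, PPh3, diisopropyl azodicarboxylate, toluene, 0 °C) should give the (4R)-4-nitrobenzoate F10.
   - K2CO3 in MeOH cleaves the ester and the alkynyl C–Si bond together, giving the (4R)-alkynol F11.
   - Silylation (t-BuMe2SiCl, imidazole, DMF) returns to 25.

Further compounds
F1 | step 12 | (6S)-allylic alcohol, C4=C5 vinyl, from 18 | C[C@@H](O[Si](C)(C)C(C)(C)C)C[C@@H](O[Si](C)(C)C(C)(C)C)C[C@@H](O[Si](CC)(CC)CC)CCCCCCCCCCCC[C@H](O)C=C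
F2 | step 12 | erythro 4,5-epoxy-6-ol | C[C@@H](O[Si](C)(C)C(C)(C)C)C[C@@H](O[Si](C)(C)C(C)(C)C)C[C@@H](O[Si](CC)(CC)CC)CCCCCCCCCCCC[C@H](O)[C@H]1CO1
F3 | step 12 | trans-5,6-epoxy-4-ol (primary alcohol at C4) | C[C@@H](O[Si](C)(C)C(C)(C)C)C[C@@H](O[Si](C)(C)C(C)(C)C)C[C@@H](O[Si](CC)(CC)CC)CCCCCCCCCCCC[C@@H]1O[C@H]1CO
F4 | step 12 | trans-5,6-epoxy aldehyde (C4 aldehyde) | C[C@@H](O[Si](C)(C)C(C)(C)C)C[C@@H](O[Si](C)(C)C(C)(C)C)C[C@@H](O[Si](CC)(CC)CC)CCCCCCCCCCCC[C@@H]1O[C@H]1C=O
F5 | step 21 | C19-hydroxy methyl ynoate | C[C@@H](O[Si](C)(C)C(C)(C)C)C[C@@H](O[Si](C)(C)C(C)(C)C)C[C@@H](O)CCCCCCCCCCCC[C@@H]1O[C@H]1[C@H](O[Si](C)(C)C(C)(C)C)C#CC(=O)OC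
F6 | step 21 | hydroxy ynoic acid | C[C@@H](O[Si](C)(C)C(C)(C)C)C[C@@H](O[Si](C)(C)C(C)(C)C)C[C@@H](O)CCCCCCCCCCCC[C@@H]1O[C@H]1[C@H](O[Si](C)(C)C(C)(C)C)C#CC(=O)O
F7 | step 21 | mixed anhydride of F6 with 2-methyl-6-nitrobenzoic acid | C[C@@H](O[Si](C)(C)C(C)(C)C)C[C@@H](O[Si](C)(C)C(C)(C)C)C[C@@H](O)CCCCCCCCCCCC[C@@H]1O[C@H]1[C@H](O[Si](C)(C)C(C)(C)C)C#CC(=O)OC(=O)c2c(C)cccc2[N+](=O)[O-]
F8 | step 21 | macrocyclic ynoate, tris(tert-butyldimethylsilyl) ether | C[C@@H](O[Si](C)(C)C(C)(C)C)C[C@@H](O[Si](C)(C)C(C)(C)C)C[C@@H]1CCCCCCCCCCCC[C@@H]2O[C@H]2[C@H](O[Si](C)(C)C(C)(C)C)C#CC(=O)O1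
F9 | step 14 | erythro (4S)-propargylic alcohol | C[C@@H](O[Si](C)(C)C(C)(C)C)C[C@@H](O[Si](C)(C)C(C)(C)C)C[C@@H](O[Si](CC)(CC)CC)CCCCCCCCCCCC[C@@H]1O[C@H]1[C@@H](O)C#C[Si](C)(C)C
F10 | step 14 | (4R)-4-nitrobenzoate | C[C@@H](O[Si](C)(C)C(C)(C)C)C[C@@H](O[Si](C)(C)C(C)(C)C)C[C@@H](O[Si](CC)(CC)CC)CCCCCCCCCCCC[C@@H]1O[C@H]1[C@H](OC(=O)c2ccc(cc2)[N+](=O)[O-])C#C[Si](C)(C)C
F11 | step 14 | (4R)-alkynol with terminal alkyne | C[C@@H](O[Si](C)(C)C(C)(C)C)C[C@@H](O[Si](C)(C)C(C)(C)C)C[C@@H](O[Si](CC)(CC)CC)CCCCCCCCCCCC[C@@H]1O[C@H]1[C@H](O)C#C
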